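| flask | starting material | second substrate | free catalyst | remark | time |
|---|---|---|---|---|---|
| Tuesday's | 0.10 M | 0.29 equiv | 0.81 mol% | run made earlier |  |
| Wednesday's | 0.10 M | 0.81 equiv | 0.81 mol% | run made earlier |  |
| elm | 0.10 M | 0.500 equiv | 0.81 mol% |  | 6.0 h |
| alder | 0.10 M | 1.00 equiv | 0.81 mol% |  | 6.0 h |

| run | time / h | starting material / % | catalyst intermediate A / % | target / % |
|---|---|---|---|---|
| Tuesday's | 1.00 | 76.9 | 0 | 22.2 |
| Tuesday's | 2.00 | 63.7 | 1.8 | 36.6 |
| Tuesday's | 3.00 | 51.4 | 0 | 50.6 |
| Tuesday's | 4.00 | 44.0 | 0 | 57.0 |
| Wednesday's | 0.500 | 89.4 | 2.1 | 9.9 |
| Wednesday's | 1.33 | 75.9 | 1.0 | 21.9 |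
| Wednesday's | 2.50 | 67.0 | 0.7 | 32.7 |
| Wednesday's | 4.00 | 57.1 | 2.7 | 43.6 |

(readings scatter by 1 percentage point)

1. which of these there is most of at the end, counted by the starting material in it, elm (target / starting material / catalyst intermediate A)
2. which of these there is most of at the end, counted by the starting material in it, alder (target / starting material / catalyst intermediate A)
3. final amount of the leader among these, as a percentage of the starting material charged, in elm
4. final amount of the leader among these, as a percentage of the starting material charged, in alder

- a reading or a percentage of target counts all its forms, free or not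

0.693 is the line to hold each flask against: target and starting material together read about the whole charge, so target leads once the logarithm of charge over starting material left passes it. The first readings of both runs give a starting rate constant, pseudo-first-order at this catalyst loading, of 0.243 h⁻¹.

First extreme: the catalyst lasts, and elm and alder alike keep 23.3% of the starting material. But by its last reading Wednesday's run had worked at a mean 57.6% of that constant, while Tuesday's, with less second substrate, read 84.3%. So we let activity decay exponentially, in proportion to second substrate. Taking the mean as the mid-run value gives 0.276 h⁻¹. The true mean of such a curve lies 5.16% higher, so Wednesday's decay constant becomes 0.301 h⁻¹.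

Second extreme: the flask stands until activity has gone. Its logarithm is the reach, starting rate constant over decay constant, 0.654 for alder and 1.31 for elm. Alder's reach lies below the line, so by this estimate alder keeps about 52.0% and starting material leads. The real flasks lie short of both extremes: by 6.0 h alder has used 89.3% of its reach and elm 67.2%. We reckon 55.8% starting material in alder and 58.5% target in elm.

The forecast gives target at 59% in elm and starting material at 54% in alder: “This call is fairly close.” The simulation gives target at 59.3% in elm and starting material at 57.0% in alder.

    starting material + free catalyst ⇌ catalyst intermediate A (K = 3.40 M⁻¹, k = 1800 M⁻¹ h⁻¹)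
    catalyst intermediate A → free catalyst + target (k = 180 h⁻¹)
    second substrate + free catalyst ⇌ catalyst intermediate B (K = 27.0 M⁻¹, k = 200 M⁻¹ h⁻¹)
    catalyst intermediate B → free catalyst + second product (k = 36.0 h⁻¹)
    free catalyst + target ⇌ idle complex, settled at all times (K = 4.00 M⁻¹)
    catalyst intermediate B → spent catalyst (k = 1.40 h⁻¹)

At the asked time in alder, catalyst intermediate B goes on to free catalyst and second product 26 times for each time it goes to spent catalyst, and spent catalyst stands at 85.8% of the catalyst charged. After 60.0 h alder holds 51.3% starting material, beside the 52.0% its reach gave. For a neighbour of alder charged with 1.4 mol% of free catalyst, we scale the starting constant with loading and hold the decay: the reach becomes 1.13, leaving 36.4%. Computed, that neighbour keeps 36.1% starting material, and target leads at 63.9%.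

(The runs are simulated on assumed constants.)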